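Everything rests on closing ring A at the C10–C1 bond (eudesmane numbering), the bond to the quaternary, methyl-bearing ring-fusion carbon. The route exploits that C1 is the vinylogous terminus of the C15 carbonyl (C15–C4=C3–C2–C1): hydrogen-atom transfer to the C9=C10 olefin of a carvone-derived ring B gives the tertiary C10 radical, which adds 6-endo to C1 of a dienal arm held on C5. One operation sets the C10 quaternary stereocentre, the trans-decalin and the C3=C4–C15 enal that becomes the allylic coumarate. The precursor is a cis-3,5-disubstituted 2-methylcyclohexene bearing the finished C7 acrylate and a 2-substituted penta-2,4-dienal, assembled by Claisen rearrangement of a cis-carveol-type alcohol.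

Key step: step 9

Assumption: eudesmane numbering is used for all ring atoms (C10 = methyl-bearing fusion carbon, C5 = fusion CH, C7 = acrylate-bearing carbon, C15 = oxygenated carbon on C4); the SMILES encodes the 5α-H, 7β, 10β-methyl trans-decalin, (5R,7R,10R).

Step 1
Reactants: 1 (S)-(+)-carvone
Product: 2 (5S)-5-(3-chloroprop-1-en-2-yl)-2-methylcyclohex-2-en-1-one
Conditions: Ca(OCl)2, solid CO2, CH2Cl2/H2O, 0 °C to rt
Reagents that add atoms: calcium hypochlorite, [Ca+2].[O-]Cl.[O-]Cl
Why: Ene-type allylic chlorination by hypochlorous acid made in situ should attack only the electron-rich 1,1-disubstituted olefin (the enone olefin is deactivated) and touches no stereocentre.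

Step 2
Reactants: 2 (5S)-5-(3-chloroprop-1-en-2-yl)-2-methylcyclohex-2-en-1-one
Product: 3 2-[(1S)-4-methyl-5-oxocyclohex-3-en-1-yl]prop-2-enal
Conditions: NMO, KI (cat.), MeCN, rt to 40 °C
Reagents that add atoms: N-methylmorpholine N-oxide, C[N+]1([O-])CCOCC1
Why: Ganem (Kornblum-type) N-oxide oxidation, in which iodide-assisted SN2 displacement by the N-oxide oxygen and base-induced N–O cleavage should give the 2-substituted acrolein, the SN2 and SN2' paths converging on the same product.

Step 3
Reactants: 3 2-[(1S)-4-methyl-5-oxocyclohex-3-en-1-yl]prop-2-enal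
Product: 4 2-[(1S)-4-methyl-5-oxocyclohex-3-en-1-yl]prop-2-enoic acid
Conditions: NaClO2, NaH2PO4, 2-methyl-2-butene, t-BuOH/H2O, 0 °C to rt
Reagents that add atoms: sodium chlorite, [Na+].[O-]Cl=O
Why: Pinnick oxidation should convert the enal into the acrylic acid without touching the enone or either olefin, the scavenger removing hypochlorous acid.

Step 4
Reactants: 4 2-[(1S)-4-methyl-5-oxocyclohex-3-en-1-yl]prop-2-enoic acid
Product: 5 methyl 2-[(1S)-4-methyl-5-oxocyclohex-3-en-1-yl]prop-2-enoate
Conditions: MeI, K2CO3, DMF, 0 °C to rt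
Reagents that add atoms: iodomethane, CI
Why: Carboxylate O-alkylation (SN2 on iodomethane) is chosen over a diazoalkane, which would add to the acrylate as a 1,3-dipole.

Step 5
Reactants: 5 methyl 2-[(1S)-4-methyl-5-oxocyclohex-3-en-1-yl]prop-2-enoate
Product: 6 methyl 2-[(1S,5S)-5-hydroxy-4-methylcyclohex-3-en-1-yl]prop-2-enoate (cis alcohol)
Conditions: NaBH4, CeCl3·7H2O, MeOH, −78 °C
Reagents that add atoms: none
Why: Luche 1,2-reduction, in which axial hydride attack on the half-chair with the C7 substituent equatorial should give the cis alcohol (substrate control, as for carvone itself), the acrylate ester being inert at −78 °C.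

Step 6
Reactants: 6 methyl 2-[(1S,5S)-5-hydroxy-4-methylcyclohex-3-en-1-yl]prop-2-enoate; 7 butyl vinyl ether
Product: 9 methyl 2-[(1R,5S)-4-methyl-5-(2-oxoethyl)cyclohex-3-en-1-yl]prop-2-enoate, via allyl vinyl ether 8 (not isolated)
Conditions: Pd(OCOCF3)2 (cat.), 4,7-diphenyl-1,10-phenanthroline (cat.), Et3N (cat.), 7 as solvent, 75 °C; then toluene, BHT (cat.), 160 °C, sealed tube
Reagents that add atoms: none
Why: Transfer vinylation catalysed by divalent palladium followed by a thermal Claisen [3,3] rearrangement, whose suprafacial shift delivers the new C5–C4 bond on the face that carried oxygen, hence cis to the C7 acrylate, and moves the olefin to C9=C10.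

Step 7
Reactants: 9 methyl 2-[(1R,5S)-4-methyl-5-(2-oxoethyl)cyclohex-3-en-1-yl]prop-2-enoate
Product: 10 methyl 2-[(1R,5S)-5-[2-(tert-butyldimethylsilyloxy)ethenyl]-4-methylcyclohex-3-en-1-yl]prop-2-enoate (E/Z mixture)
Conditions: TBSOTf, Et3N, CH2Cl2, 0 °C
Reagents that add atoms: tert-butyldimethylsilyl trifluoromethanesulfonate, CC(C)(C)[Si](C)(C)OS(=O)(=O)C(F)(F)F
Why: Soft enolisation with silyl triflate and amine should give the aldehyde-derived silyl enol ether (only C4 is enolisable) without the strong base that would trigger Michael closure onto the acrylate.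

Step 8
Reactants: 10 methyl 2-[(1R,5S)-5-[2-(tert-butyldimethylsilyloxy)ethenyl]-4-methylcyclohex-3-en-1-yl]prop-2-enoate; 11 acrolein diethyl acetal
Product: 13 methyl 2-[(1R,5R)-4-methyl-5-[(2E)-1-oxopenta-2,4-dien-2-yl]cyclohex-3-en-1-yl]prop-2-enoate, via ethoxy aldol 12 (not isolated)
Conditions: TMSOTf (cat.), CH2Cl2, −78 °C; then DBU, 0 °C to rt
Reagents that add atoms: none
Why: Mukaiyama-type aldol addition of the enol silane to the alkoxyallyl cation at its acetal carbon followed by E1cB loss of ethanol should give the dienal, whose (E) geometry (vinyl cis to the ring, trans to the formyl group) is the thermodynamic one for a 2-alkyl-2-enal.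

Step 9
Reactants: 13 methyl 2-[(1R,5R)-4-methyl-5-[(2E)-1-oxopenta-2,4-dien-2-yl]cyclohex-3-en-1-yl]prop-2-enoate
Product: 15 methyl (5R,7R,10R)-15-oxoeudesma-3,11(13)-dien-12-oate, via deconjugated aldehyde 14 (not isolated)
Conditions: Fe(acac)3 (30 mol%), PhSiH3, EtOH/ethylene glycol, 60 °C, 0.01 M; then DBU (cat.), CH2Cl2, rt
Reagents that add atoms: none
Why: Proposed new method: Hydrogen-atom transfer from the iron hydride (Fe(acac)3/PhSiH3) to C9 of the trisubstituted C9=C10 olefin gives the tertiary C10 radical, which adds to the terminal carbon C1 of the s-cis dienal in a vinylogous (1,6) Giese addition; divalent iron reduces the resulting oxapentadienyl radical to the dienolate, ethanol protonates it at C4, and DBU moves the olefin into conjugation. The closest known reaction type is the Fe(acac)3/PhSiH3 reductive olefin coupling (Giese addition initiated by metal-hydride hydrogen-atom transfer, also intramolecular) onto enones, enals and acrylates, and 1,6-additions of alkyl radicals to 2,4-dienoates are known under tin hydride and photoredox conditions; the extension here is the 2,4-dienal acceptor. Ring A closes in the 6-endo-trig mode, the only one open to the C10 radical, since attack at C3 would be 4-exo and attack at C2 would give an unstabilised primary radical. The new stereocentre C10 is controlled by C5 and C7: their cis-1,3 relationship keeps the dienal arm and the acrylate equatorial, and an equatorial arm should reach the C10 radical on its equatorial face, so that C1 becomes equatorial, the methyl group axial and the ring fusion trans. The step needs hydrogen-atom transfer to the electron-rich C9=C10 olefin rather than to the two acceptor olefins, the same chemoselectivity on which the parent coupling rests, and it needs the acrylate to stay out of the radical step, which is secured by its position (it can reach C10 only from a diaxial conformer) and by high dilution.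

Step 10
Reactants: 15 methyl (5R,7R,10R)-15-oxoeudesma-3,11(13)-dien-12-oate
Product: 16 methyl (5R,7R,10R)-15-hydroxyeudesma-3,11(13)-dien-12-oate
Conditions: NaBH4, CeCl3·7H2O, MeOH, −40 °C
Reagents that add atoms: none
Why: Luche reduction is selective for the conjugated aldehyde (1,2-addition) over the methyl acrylate and creates no stereocentre.

Step 11
Reactants: 16 methyl (5R,7R,10R)-15-hydroxyeudesma-3,11(13)-dien-12-oate; 17 (E)-p-coumaric acid
Product: 18 methyl (5R,7R,10R)-15-{[(2E)-3-(4-hydroxyphenyl)prop-2-enoyl]oxy}eudesma-3,11(13)-dien-12-oate (CNP0161949.1)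
Conditions: PPh3, DIAD, THF, 0 °C to rt
Reagents that add atoms: none
Why: Mitsunobu esterification, in which the betaine deprotonates the carboxylic acid in preference to the far less acidic phenol and the carboxylate displaces the activated primary allylic oxygen by SN2, so that no phenol protection is needed and no stereocentre is involved.

Compound list
1 | (S)-(+)-carvone, (5S)-2-methyl-5-(prop-1-en-2-yl)cyclohex-2-en-1-one | CC1=CC[C@@H](CC1=O)C(C)=C | starting material
2 | (5S)-5-(3-chloroprop-1-en-2-yl)-2-methylcyclohex-2-en-1-one (10-chlorocarvone) | CC1=CC[C@@H](CC1=O)C(=C)CCl | intermediate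
3 | 2-[(1S)-4-methyl-5-oxocyclohex-3-en-1-yl]prop-2-enal | CC1=CC[C@@H](CC1=O)C(=C)C=O | intermediate
4 | 2-[(1S)-4-methyl-5-oxocyclohex-3-en-1-yl]prop-2-enoic acid | CC1=CC[C@@H](CC1=O)C(=C)C(O)=O | intermediate
5 | methyl 2-[(1S)-4-methyl-5-oxocyclohex-3-en-1-yl]prop-2-enoate | CC1=CC[C@@H](CC1=O)C(=C)C(=O)OC | intermediate
6 | methyl 2-[(1S,5S)-5-hydroxy-4-methylcyclohex-3-en-1-yl]prop-2-enoate, hydroxyl cis to the acrylate-bearing carbon | CC1=CC[C@@H](C[C@@H]1O)C(=C)C(=O)OC | intermediate
7 | butyl vinyl ether | C=COCCCC | starting material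
8 | methyl 2-[(1S,5S)-5-(ethenyloxy)-4-methylcyclohex-3-en-1-yl]prop-2-enoate (allyl vinyl ether, not isolated) | CC1=CC[C@@H](C[C@@H]1OC=C)C(=C)C(=O)OC | intermediate
9 | methyl 2-[(1R,5S)-4-methyl-5-(2-oxoethyl)cyclohex-3-en-1-yl]prop-2-enoate, the two ring substituents cis | CC1=CC[C@H](C[C@H]1CC=O)C(=C)C(=O)OC | intermediate
10 | methyl 2-[(1R,5S)-5-[2-(tert-butyldimethylsilyloxy)ethenyl]-4-methylcyclohex-3-en-1-yl]prop-2-enoate, E/Z mixture at the enol ether | CC1=CC[C@H](C[C@H]1C=CO[Si](C)(C)C(C)(C)C)C(=C)C(=O)OC | intermediate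
11 | acrolein diethyl acetal (3,3-diethoxyprop-1-ene) | C=CC(OCC)OCC | starting material
12 | methyl 2-[(1R,5S)-5-(3-ethoxy-1-oxopent-4-en-2-yl)-4-methylcyclohex-3-en-1-yl]prop-2-enoate, mixture at the two side-chain centres (not isolated) | CC1=CC[C@H](C[C@H]1C(C=O)C(OCC)C=C)C(=C)C(=O)OC | intermediate
13 | methyl 2-[(1R,5R)-4-methyl-5-[(2E)-1-oxopenta-2,4-dien-2-yl]cyclohex-3-en-1-yl]prop-2-enoate, vinyl group cis to the ring across C4=C3 | CC1=CC[C@H](C[C@H]1/C(C=O)=C\C=C)C(=C)C(=O)OC | intermediate
14 | methyl 15-oxoeudesma-2,11(13)-dien-12-oate, trans-fused as in 15, C4 epimers (not isolated) | C=C(C(=O)OC)[C@@H]1CC[C@@]2(C)CC=CC(C=O)[C@@H]2C1 | intermediate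
15 | methyl (5R,7R,10R)-15-oxoeudesma-3,11(13)-dien-12-oate, trans-decalin with 5α-H, 10β-methyl, 7β-acrylate | C=C(C(=O)OC)[C@@H]1CC[C@@]2(C)CCC=C(C=O)[C@@H]2C1 | intermediate
16 | methyl (5R,7R,10R)-15-hydroxyeudesma-3,11(13)-dien-12-oate | C=C(C(=O)OC)[C@@H]1CC[C@@]2(C)CCC=C(CO)[C@@H]2C1 | intermediate
17 | (E)-p-coumaric acid, (2E)-3-(4-hydroxyphenyl)prop-2-enoic acid | OC(=O)/C=C/c1ccc(O)cc1 | starting material
18 | methyl (5R,7R,10R)-15-{[(2E)-3-(4-hydroxyphenyl)prop-2-enoyl]oxy}eudesma-3,11(13)-dien-12-oate (CNP0161949.1) | C=C(C(=O)OC)[C@@H]1CC[C@@]2(C)CCC=C(COC(=O)/C=C/c3ccc(O)cc3)[C@@H]2C1 | target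

Total step count: 11. Longest linear sequence: 11 steps, from (S)-(+)-carvone 1.

Steps most likely to fail

1. Step 9 (Proposed new method). Hydrogen-atom transfer may go to the terminal olefin of the dienal and reduce the diene instead of starting the cyclisation, and closure on the axial face of the C10 radical would give the cis ring fusion. The fallback uses known chemistry, sets out from aldehyde 9 and comes back at target 18. Organocatalytic α-methylenation of 9 (aqueous formaldehyde, pyrrolidine, propionic acid) should give the 2-substituted acrolein F1. Nozaki–Hiyama–Kishi addition of vinyl bromide (CrCl2, NiCl2 cat., DMF), which spares the ester, should give the divinyl carbinol F2, and Dess–Martin oxidation the cross-conjugated divinyl ketone F3. The established Fe(acac)3/PhSiH3 1,4-Giese cyclisation onto the vinyl ketone arm (6-endo at C1, the only reachable terminus) closes the same C10–C1 bond and should give the 4-methylene-3-ketone F4. Luche reduction should give the allylic alcohol F5, and SOCl2 with allylic transposition the primary allylic chloride F6. Alkylation of the carboxylate of 17 (KHCO3, DMF) with F6 then gives 18.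

2. Step 8. The enol silane may attack the alkoxyallyl cation at its γ-carbon, the aldehyde enolate formed during the elimination may close onto the acrylate, and the dienal may dimerise on concentration. The fallback sets out from silyl enol ether 10 and comes back at dienal 13. Vilsmeier formylation of 10 (DMF/(COCl)2, then aqueous K2CO3) should give the 2-substituted malonaldehyde F7. Tf2O/2,6-lutidine should convert it into the (E)-enol triflate F8, and Stille coupling with tributyl(vinyl)stannane (Pd(PPh3)4, LiCl, THF) gives 13.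

3. Step 6. The cis vinyl ether must rearrange through a half-chair with both substituents axial, so retro-ene loss of acetaldehyde and thermal polymerisation of the acrylate may outrun the [3,3] shift. The fallback sets out from alcohol 6 and comes back at aldehyde 9. Eschenmoser–Claisen rearrangement with N,N-dimethylacetamide dimethyl acetal (xylene, 130 °C), which runs through a ketene N,O-acetal at lower temperature, should give the dimethylamide F9. Chemoselective reduction of the tertiary amide with Cp2Zr(H)Cl (THF, rt), which spares the ester, gives 9.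

Further compounds
F1 | step 9 | methyl 2-[cis-4-methyl-5-(3-oxoprop-1-en-2-yl)cyclohex-3-en-1-yl]prop-2-enoate | CC1=CC[C@H](C[C@H]1C(=C)C=O)C(=C)C(=O)OC
F2 | step 9 | methyl 2-[cis-5-(3-hydroxypenta-1,4-dien-2-yl)-4-methylcyclohex-3-en-1-yl]prop-2-enoate (carbinol epimers) | CC1=CC[C@H](C[C@H]1C(=C)C(O)C=C)C(=C)C(=O)OC
F3 | step 9 | methyl 2-[cis-4-methyl-5-(3-oxopenta-1,4-dien-2-yl)cyclohex-3-en-1-yl]prop-2-enoate | CC1=CC[C@H](C[C@H]1C(=C)C(=O)C=C)C(=C)C(=O)OC
F4 | step 9 | methyl 3-oxoeudesma-4(15),11(13)-dien-12-oate (5α-H, 7β, 10β-methyl) | C=C(C(=O)OC)[C@@H]1CC[C@@]2(C)CCC(=O)C(=C)[C@@H]2C1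
F5 | step 9 | methyl 3-hydroxyeudesma-4(15),11(13)-dien-12-oate (C3 epimers) | C=C(C(=O)OC)[C@@H]1CC[C@@]2(C)CCC(O)C(=C)[C@@H]2C1
F6 | step 9 | methyl 15-chloroeudesma-3,11(13)-dien-12-oate | C=C(C(=O)OC)[C@@H]1CC[C@@]2(C)CCC=C(CCl)[C@@H]2C1
F7 | step 8 | methyl 2-[cis-5-(1,3-dioxopropan-2-yl)-4-methylcyclohex-3-en-1-yl]prop-2-enoate (enolised malonaldehyde) | CC1=CC[C@H](C[C@H]1C(C=O)C=O)C(=C)C(=O)OC
F8 | step 8 | methyl 2-[cis-4-methyl-5-[(1E)-3-oxo-1-(trifluoromethylsulfonyloxy)prop-1-en-2-yl]cyclohex-3-en-1-yl]prop-2-enoate | CC1=CC[C@H](C[C@H]1/C(C=O)=C\OS(=O)(=O)C(F)(F)F)C(=C)C(=O)OC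
F9 | step 6 | methyl 2-[cis-5-[2-(dimethylamino)-2-oxoethyl]-4-methylcyclohex-3-en-1-yl]prop-2-enoate | CC1=CC[C@H](C[C@H]1CC(=O)N(C)C)C(=C)C(=O)OC
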